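**Assumption:** the target has no stereocenters, so there is no enantiomer to set. The prenyl and chromene alkenes need no descriptors.

## Retrosynthetic overview
1. The 1,3-diketone of **7** disconnects by Claisen condensation into the A-ring methyl ketone **3** and the B-ring methyl ester **6**.
2. The 2,2-dimethylchromene ring of **3** is made on 2,4-dihydroxyacetophenone **1** with prenal **2**, by way of a dearomatized o-quinone methide and oxa-6π electrocyclization. This is the key step, and it also picks C-5 over C-3 of the resorcinol-type ring.
3. The B-ring prenyl group of **6** comes from direct ortho C-prenylation of methyl paraben **4**.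
4. Ring order: the chromene ring forms first, then the prenylated benzoate is made separately, and the diketone is formed last.

## Route

**Step 1 (key step)**
Reactants: **1** 2,4-dihydroxyacetophenone; **2** 3-methylbut-2-enal (prenal)
Product: **3** 1-(7-hydroxy-2,2-dimethyl-2H-chromen-6-yl)ethan-1-one
Conditions: pyridine, reflux (115 °C), 16–24 h
Reagents that add atoms: prenal **2**, CC(C)=CC=O (all its carbons and its oxygen are incorporated, with loss of H2O)
Why: The 4-OH (the 2-OH is locked in an H-bond with the acetyl) condenses with prenal at the less hindered C-5, dearomatizing the ring to an o-quinone methide. Oxa-6π electrocyclization and rearomatization then give the linear 6-acetyl-7-hydroxychromene, and C-3, which is flanked by two oxygens, reacts less. This is a Knoevenagel condensation/6π-oxa-electrocyclization chromene annulation. No stereocenter forms.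

**Step 2**
Reactants: **4** methyl 4-hydroxybenzoate; **5** prenyl bromide
Product: **6** methyl 4-hydroxy-3-(3-methylbut-2-en-1-yl)benzoate
Conditions: EtMgBr (1.0 equiv), toluene/Et2O, 0 °C, then remove Et2O; **5** (1.1 equiv), toluene, 60 °C, 6 h; aq. NH4Cl work-up
Reagents that add atoms: prenyl bromide **5**, CC(C)=CCBr (supplies the prenyl group)
Why: The magnesium phenoxide in a non-polar solvent keeps the oxygen tied up and delivers the prenyl electrophile to the ortho carbon. This is a dearomative C-alkylation that gives a 6-prenylcyclohexa-2,4-dienone, which tautomerizes back to the phenol. The para position is blocked by the ester, and no stereocenter forms.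

**Step 3**
Reactants: **3** ketone; **6** ester
Product: **7** Glyinflanin C
Conditions: LiHMDS (5 equiv), THF, –78 °C to 60 °C, 16 h; quench with 1 M HCl to pH 4–5 at 0 °C
Reagents that add atoms: none (the methoxy group leaves as MeOH)
Why: The excess base fully deprotonates both phenols and forms the ketone enolate, which attacks the ester (Claisen condensation) and drives the reaction as the stabilized 1,3-diketonate. Mild, brief acidification avoids cyclization to the flavone and damage to the chromene. There is no stereocenter to set.

**Atom check**
- Step 1: C8H8O3 + C5H8O − H2O = C13H14O3 (**3**).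
- Step 2: C8H8O3 + C5H9Br − HBr = C13H16O3 (**6**).
- Step 3: C13H14O3 + C13H16O3 − CH3OH = C25H26O5.
- **7** has the same formula. Its SMILES matches the target: 4-hydroxy-3-prenylphenyl ketone, 1,3-diketone, and 6-acyl-7-hydroxy-2,2-dimethylchromene.

**Functional-group survival**
- The chromene alkene and prenyl alkene tolerate base and pyridine.
- The ester in step 2 survives 1 equiv of Grignard because the phenol is deprotonated first.

## Compound list
1 | 2,4-dihydroxyacetophenone | CC(=O)c1ccc(O)cc1O | starting material
2 | 3-methylbut-2-enal (prenal) | CC(C)=CC=O | starting material
3 | 1-(7-hydroxy-2,2-dimethyl-2H-chromen-6-yl)ethanone | CC(=O)c1cc2C=CC(C)(C)Oc2cc1O | intermediate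
4 | methyl 4-hydroxybenzoate | COC(=O)c1ccc(O)cc1 | starting material
5 | prenyl bromide | CC(C)=CCBr | starting material
6 | methyl 4-hydroxy-3-prenylbenzoate | COC(=O)c1ccc(O)c(CC=C(C)C)c1 | intermediate
7 | Glyinflanin C (achiral) | CC(C)=CCc1cc(C(=O)CC(=O)c2cc3c(cc2O)OC(C)(C)C=C3)ccc1O | target

**Total steps:** 3. **Longest linear sequence:** 2 steps (1→3→7, or 4→6→7).

## Three steps most likely to fail
1. **Step 3, Claisen condensation with two free phenols.** The phenoxide-bearing ester is a poor electrophile.
   - Fallback: protect the B-ring phenol of **6** as its TBS ether and hydrolyze to the acid chloride. Acylate the phenol of **3**, then run a Baker–Venkataraman rearrangement (KOtBu) and remove the TBS group with TBAF/AcOH.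
2. **Step 2, ortho C-prenylation.** O-alkylation and di-prenylation compete.
   - Fallback: iodinate **4** with NIS/AcOH to give methyl 4-hydroxy-3-iodobenzoate, then couple it with prenyl-Bpin or prenyl-BF3K under Pd catalysis.
3. **Step 1, C-5 versus C-3 regioselectivity and yield.**
   - Fallback: alkylate the 4-OH of **1** selectively with 3-chloro-3-methylbut-1-yne (K2CO3, KI, CuI, acetone) to give the propargyl ether. Then heat in N,N-diethylaniline at ~200 °C for aryl propargyl ether cyclization to the linear chromene **3**.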